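The vessel is closed and stirred: J turns L into D, X competes for the same J (a competing substrate), and X also goes to G without J.

| setting | Wednesday's | flask |
|---|---|---|
| L | 0.022 M | 0.022 M |
| X | 0.50 equiv | 0.500 equiv |
| J | 0.01 mol% | 0.01 mol% |
| remark | the very flask that is asked about, followed so far |  |

Wednesday's run (percent of the L charged)

| time / s | D / % | L / % |
|---|---|---|
| 20.0 | 15.8 | 84.6 |
| 40.0 | 31.0 | 68.2 |
| 60.0 | 44.9 | 54.7 |
| 80.0 | 58.0 | 42.3 |
| 120 | 79.1 | 21.7 |

(standard deviation of a reading: 0.3 percentage points)

- the numbers in the tables scatter with a standard deviation of 0.3 percentage points
- steps under discussion: L + J <-> Z; Z -> J + D; X + J <-> Q; Q -> J + E; 2 X -> G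
- no earlier run changes the charge of J; that part of a forecast is a guess

1. apparent order in J when 50 % of the L are converted (percent change of the rate of making D for one percent more J charged)

I ask first which given numbers must be known well. The loading 0.01 mol% need not be, for J is far scarcer than L, so bound forms take little from the solution and every step through J scales with J. At one fraction of L left, the product of J charged and time is then the same, so one percent more J gets there on a clock one percent shorter. The step that makes G runs without J and so loses one percent of its time, which leaves a little more X at that point. My rule is therefore that the order in J equals one plus the order in X times the X lost to G per X present.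

So the number that matters is the mid-point time, the time at which the fraction of L left reaches 50 %: between the readings it is 1.13 min. A scatter of 0.3 percentage points against a fall of 12 points barely moves it. No run shows X, so I commit only to an order just below one.

The forecast says 0.98, on the grounds that “More X then competes for J, which pulls the order slightly below 1”.

The simulation gives 0.98, and at that point the apparent order in X is −0.19.

    L + J ⇌ Z (K = 322 M⁻¹, k = 1.34 × 10⁵ M⁻¹ s⁻¹)
    Z → J + D (k = 113 s⁻¹)
    X + J ⇌ Q (K = 110 M⁻¹, k = 3.65 × 10⁵ M⁻¹ s⁻¹)
    Q → J + E (k = 12.4 s⁻¹)
    2 X → G (k = 0.0823 M⁻¹ s⁻¹)

With c(X) as charged, the step that makes G removes X at a relative rate of 0.109 min⁻¹. Over the mid-point time that is 12.2 % of the X present, and multiplied by the order in X it puts the order in J at 0.977.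

Readings and results come from a simulation from invented constants; the scatter is artificial.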